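**Retrosynthetic overview**

1. The target comes from a cis-cyclohex-4-ene-1,3-diol by oxidation of its secondary allylic carbinol; all carbons and the quaternary stereocentre are then already in place.
2. The enediol comes from a dioxolane-masked 3-oxo aldehyde (C22) and a C3 allyl 1,3-dinucleophile (a γ-borylallylborane made in the flask from allenylboronic acid pinacol ester and diisopinocampheylborane) by a one-pot double allylboration: bond C1–C2 forms first, bond C4–C5 second, and the second event closes the only ring (target ring numbering, C1 = carbonyl carbon).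
3. Enabling feature: in ring atoms C1 to C6 the β-hydroxy ketone triad O=C1–C6H2–C5(OH) faces the allylic triad C2=C3–C4H2. This is a 1,3-dielectrophile/1,3-dinucleophile pairing in which C2 can carry boron and a transient stereocentre that is relayed across the ring to C5 and disappears when C2=C3 forms.
4. The masked oxo aldehyde comes from the β-keto ester made from icosanoyl chloride and Meldrum's acid.

Key step: step 5

Remark (assumption): the γ-borylallylborane made from (+)-diisopinocampheylborane is taken to attack the re face of an unhindered aliphatic aldehyde, as the parent allyl reagent of the same borane does. Should the sense be the reverse, the borane from (+)-α-pinene is used instead.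

**Step 1**
Reactants: 1 icosanoyl chloride; 2 Meldrum's acid (2,2-dimethyl-1,3-dioxane-4,6-dione)
Product: 4 ethyl 3-oxodocosanoate, via acyl Meldrum's acid 3 (not isolated)
Conditions: pyridine (2 equiv), CH2Cl2, 0 → 23 °C; then EtOH, reflux
Reagents that add atoms: ethanol, CCO
Why: C-acylation of Meldrum's acid followed by ethanolysis with loss of acetone and CO2 is the standard Meldrum's acid route to long-chain β-keto esters and involves no stereocentre.

**Step 2**
Reactants: 4 ethyl 3-oxodocosanoate
Product: 5 ethyl 2-(2-nonadecyl-1,3-dioxolan-2-yl)acetate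
Conditions: HOCH2CH2OH, TsOH·H2O (cat.), toluene, reflux, Dean–Stark trap
Reagents that add atoms: ethylene glycol, OCCO
Why: acid-catalysed ketalisation with azeotropic removal of water converts only the ketone of a β-keto ester and removes the acidic 1,3-dicarbonyl CH2 for the steps that follow.

**Step 3**
Reactants: 5 ethyl 2-(2-nonadecyl-1,3-dioxolan-2-yl)acetate
Product: 6 2-(2-nonadecyl-1,3-dioxolan-2-yl)acetaldehyde
Conditions: iBu2AlH (1.1 equiv), CH2Cl2, −78 °C; MeOH, then aq. KNaC4H4O6
Reagents that add atoms: none
Why: partial ester reduction with iBu2AlH at low temperature should stop at the aluminium hemiacetal, which is held by chelation to a dioxolane oxygen and gives the aldehyde only on work-up.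

**Step 4**
Reactants: 7 (−)-α-pinene (two equivalents are built into the product); 8 borane–dimethyl sulfide
Product: 9 (+)-diisopinocampheylborane
Conditions: 8 (1 equiv), 7 (2.3 equiv), THF, 0 °C; crystallisation at 0 °C
Reagents that add atoms: (−)-α-pinene (second equivalent of 7), CC1=CC[C@H]2C[C@@H]1C2(C)C
Why: two molecules of 7 add to one BH3 (2 C10H16 + BH3·SMe2 → (C10H17)2BH + Me2S), since hydroboration of this trisubstituted alkene stops at the dialkylborane, each B–H adds syn from the face opposite the gem-dimethyl bridge with boron on the less substituted carbon, and equilibration with the excess pinene should enrich the crystalline reagent to essentially one enantiomer.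

**Step 5**
Reactants: 6 2-(2-nonadecyl-1,3-dioxolan-2-yl)acetaldehyde; 9 (+)-diisopinocampheylborane; 10 allenylboronic acid pinacol ester
Product: 15 (1S,3S)-1-nonadecylcyclohex-4-ene-1,3-diol, via γ-borylallylborane 11 (not isolated), via boryl carbinol borinate 12 (not isolated), via keto allylboronate 13 (not isolated), via diol monoborate 14 (not isolated)
Conditions: 10, 9, toluene, 0 °C; 6, −78 °C; then TsOH·H2O (cat.), THF–H2O, 23 → 40 °C; then H2O2, aq. NaHCO3, 0 °C
Reagents that add atoms: water, O
Why: Proposed new method: hydroboration of the terminal C=C of 10 by 9 gives, after 1,3-boratropic equilibration, the E-configured γ-borylallylborane 11, whose boron-bearing carbon adds to the aldehyde of 6 through a chair Zimmerman–Traxler transition state (bond C1–C2 in the ring numbering of 16, intermediate 12); the acid then cleaves the borinate and the dioxolane (13), and the α-substituted pinacol allylboronate adds to the freed ketone within the molecule, boron binding the ketone oxygen while the CH2 terminus of the allyl unit attacks (bond C4–C5, intermediate 14), an addition that the acid should also accelerate by protonating a pinacolate oxygen. The closest known reaction types are the one-pot double allylboration of two aldehydes with γ-borylallylboranes and the tandem allylboration of keto aldehydes that closes cyclohexanols, and what is new is a ring closure in which the boron-bearing α-carbon rather than the γ-carbon carries the tether, so that the cis alkene C2=C3 is formed inside the ring. The single ring is closed as a six-membered carbocycle, 6-exo-trig at the carbonyl group and endo with respect to the allyl unit, through a boat-shaped bicyclo[2.2.2]-like transition state with C2 and C5 as bridgeheads. The secondary carbinol of 12 becomes S by reagent control (re-face delivery by the isopinocampheyl groups on boron) and the boron-bearing carbon becomes R through the E geometry of 11 (anti adduct), and because boron can reach the ketone oxygen only on its own face of the forming ring this one C–B centre fixes S at the quaternary carbinol and the cis relation of the two hydroxyls in 15. The step needs reaction at the aldehyde before the ketone and a substrate that does not enolise as a 3-oxo aldehyde, both secured by the dioxolane, a single alkene geometry of 11, secured by equilibration to the E isomer, and distinction of the two CH2 arms of the carbinol carbon, secured by the tether instead of by size. Both relay centres are removed again, C2 when the alkene forms and the secondary carbinol in step 6, so that only the quaternary centre remains.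

**Step 6**
Reactants: 15 (1S,3S)-1-nonadecylcyclohex-4-ene-1,3-diol
Product: 16 (S)-5-hydroxy-5-nonadecylcyclohex-2-en-1-one
Conditions: activated MnO2 (excess), CH2Cl2, 23 °C
Reagents that add atoms: none
Why: MnO2 oxidises the secondary allylic alcohol selectively under neutral conditions, the tertiary alcohol cannot be oxidised, and neutrality should avoid retro-aldol opening and loss of the β-hydroxyl, so the quaternary stereocentre is kept.

**Compound list**

1 | icosanoyl chloride | CCCCCCCCCCCCCCCCCCCC(=O)Cl | starting material
2 | Meldrum's acid (2,2-dimethyl-1,3-dioxane-4,6-dione) | CC1(C)OC(=O)CC(=O)O1 | starting material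
3 | 5-(1-hydroxyicosylidene)-2,2-dimethyl-1,3-dioxane-4,6-dione | CCCCCCCCCCCCCCCCCCCC(O)=C1C(=O)OC(C)(C)OC1=O | intermediate
4 | ethyl 3-oxodocosanoate | CCCCCCCCCCCCCCCCCCCC(=O)CC(=O)OCC | intermediate
5 | ethyl 2-(2-nonadecyl-1,3-dioxolan-2-yl)acetate | CCCCCCCCCCCCCCCCCCCC1(CC(=O)OCC)OCCO1 | intermediate
6 | 2-(2-nonadecyl-1,3-dioxolan-2-yl)acetaldehyde | CCCCCCCCCCCCCCCCCCCC1(CC=O)OCCO1 | intermediate
7 | (−)-α-pinene, (1S,5S)-2,6,6-trimethylbicyclo[3.1.1]hept-2-ene | CC1=CC[C@H]2C[C@@H]1C2(C)C | starting material
8 | borane–dimethyl sulfide | [BH3-][S+](C)C | starting material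
9 | (+)-diisopinocampheylborane (from two molecules of (1S,5S)-α-pinene) | B([C@H]1C[C@H]2C[C@@H]([C@@H]1C)C2(C)C)[C@H]1C[C@H]2C[C@@H]([C@@H]1C)C2(C)C | intermediate
10 | 4,4,5,5-tetramethyl-2-(propa-1,2-dien-1-yl)-1,3,2-dioxaborolane (allenylboronic acid pinacol ester) | C=C=CB1OC(C)(C)C(C)(C)O1 | starting material
11 | (E)-bis(isopinocampheyl)[3-(4,4,5,5-tetramethyl-1,3,2-dioxaborolan-2-yl)prop-2-en-1-yl]borane | CC1(C)OB(/C=C/CB([C@H]2C[C@H]3C[C@@H]([C@@H]2C)C3(C)C)[C@H]2C[C@H]3C[C@@H]([C@@H]2C)C3(C)C)OC1(C)C | intermediate
12 | (2S,3R)-1-(2-nonadecyl-1,3-dioxolan-2-yl)-3-(4,4,5,5-tetramethyl-1,3,2-dioxaborolan-2-yl)pent-4-en-2-yl bis(isopinocampheyl)borinate | CCCCCCCCCCCCCCCCCCCC1(OCCO1)C[C@H](OB([C@H]2C[C@H]3C[C@@H]([C@@H]2C)C3(C)C)[C@H]2C[C@H]3C[C@@H]([C@@H]2C)C3(C)C)[C@@H](C=C)B1OC(C)(C)C(C)(C)O1 | intermediate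
13 | (3R,4S)-4-hydroxy-3-(4,4,5,5-tetramethyl-1,3,2-dioxaborolan-2-yl)pentacos-1-en-6-one | CCCCCCCCCCCCCCCCCCCC(=O)C[C@H](O)[C@@H](C=C)B1OC(C)(C)C(C)(C)O1 | intermediate
14 | 2-{[(1S,5S)-5-hydroxy-1-nonadecylcyclohex-3-en-1-yl]oxy}-4,4,5,5-tetramethyl-1,3,2-dioxaborolane | CCCCCCCCCCCCCCCCCCC[C@]1(OB2OC(C)(C)C(C)(C)O2)CC=C[C@@H](O)C1 | intermediate
15 | (1S,3S)-1-nonadecylcyclohex-4-ene-1,3-diol (cis-diol) | CCCCCCCCCCCCCCCCCCC[C@]1(O)CC=C[C@@H](O)C1 | intermediate
16 | (S)-5-hydroxy-5-nonadecylcyclohex-2-en-1-one | CCCCCCCCCCCCCCCCCCC[C@]1(O)CC=CC(=O)C1 | target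

**Step count**

Total: 6 steps. Longest linear sequence: 5 steps (steps 1, 2, 3, 5, 6); step 4 prepares the chiral borane.

**Steps most likely to fail, with fallbacks**

1. Step 5. The boat-shaped, boron-bridged ring closure may be slower than acid-promoted loss of the allylboronate (protonation at the alkene terminus, or 1,2-elimination of the β-hydroxy boronate to a diene). Incomplete equilibration of the allylborane geometry would also erode the enantiomeric purity. The fallback uses known chemistry, replaces the boron relay by stepwise chelation control and ring-closing metathesis, sets out from 6 and comes back to the route at 16. Amino-alcohol-catalysed addition of Zn(CH=CH2)2 to 6 ((−)-MIB, toluene, 0 °C, si-face delivery) should give (R)-1-(2-nonadecyl-1,3-dioxolan-2-yl)but-3-en-2-ol F1. Ketal hydrolysis (PPTS, acetone–H2O) should give (R)-3-hydroxytetracos-1-en-5-one F2. Chelation-controlled addition of CH2=CHCH2MgBr (excess, THF, −78 °C; the magnesium alkoxide chelates the ketone and the allyl group enters axially) should give (3R,5S)-5-nonadecylocta-1,7-diene-3,5-diol F3. Ring-closing metathesis with second-generation Grubbs catalyst (CH2Cl2, 40 °C) should give the trans-diol (1S,3R)-1-nonadecylcyclohex-4-ene-1,3-diol F4, which is purified by chromatography at this stage because its diastereomer would lead to the enantiomer of the target. Oxidation of F4 with MnO2 as in step 6 gives 16.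

2. Step 6. The β-hydroxy enone may open by retro-aldol cleavage and re-close (racemisation of the quaternary centre), or lose the tertiary hydroxyl by enolisation toward C6 and elimination, followed by tautomerisation to a phenol, on the oxidant surface or during work-up. The fallback carries the tertiary hydroxyl as a silyl ether through the oxidation, sets out from 15 and comes back at 16. Silylation of both hydroxyls (Et3SiOTf, 2,6-lutidine, CH2Cl2, −78 °C) should give (1S,3S)-1-nonadecyl-1,3-bis(triethylsilyloxy)cyclohex-4-ene F5. Selective methanolysis of the less hindered secondary silyl ether (PPTS, MeOH, 0 °C) should give (1S,5S)-5-nonadecyl-5-(triethylsilyloxy)cyclohex-2-en-1-ol F6. Oxidation (MnO2, or Dess–Martin periodinane with NaHCO3) should give (S)-5-nonadecyl-5-(triethylsilyloxy)cyclohex-2-en-1-one F7. Buffered HF·pyridine (THF, 0 °C) then releases 16.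

3. Step 3. The aluminium hemiacetal may collapse before the quench and be reduced further to the primary alcohol, or the aldehyde may lose the β-alkoxy group by elimination during work-up. The fallback goes through the alcohol oxidation level, sets out from 5 and comes back at 6. Full reduction with LiAlH4 (THF, 0 °C) should give 2-(2-nonadecyl-1,3-dioxolan-2-yl)ethanol F8, and Parikh–Doering oxidation (SO3·pyridine, DMSO, iPr2NEt, CH2Cl2, 0 °C) returns 6.

**Further compounds**

F1 | step 5 | (R)-1-(2-nonadecyl-1,3-dioxolan-2-yl)but-3-en-2-ol | CCCCCCCCCCCCCCCCCCCC1(C[C@@H](O)C=C)OCCO1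
F2 | step 5 | (R)-3-hydroxytetracos-1-en-5-one | CCCCCCCCCCCCCCCCCCCC(=O)C[C@@H](O)C=C
F3 | step 5 | (3R,5S)-5-nonadecylocta-1,7-diene-3,5-diol | C=C[C@H](O)C[C@](O)(CCCCCCCCCCCCCCCCCCC)CC=C
F4 | step 5 | (1S,3R)-1-nonadecylcyclohex-4-ene-1,3-diol | CCCCCCCCCCCCCCCCCCC[C@]1(O)CC=C[C@H](O)C1
F5 | step 6 | (1S,3S)-1-nonadecyl-1,3-bis(triethylsilyloxy)cyclohex-4-ene | CCCCCCCCCCCCCCCCCCC[C@]1(O[Si](CC)(CC)CC)CC=C[C@@H](O[Si](CC)(CC)CC)C1
F6 | step 6 | (1S,5S)-5-nonadecyl-5-(triethylsilyloxy)cyclohex-2-en-1-ol | CCCCCCCCCCCCCCCCCCC[C@]1(O[Si](CC)(CC)CC)CC=C[C@@H](O)C1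
F7 | step 6 | (S)-5-nonadecyl-5-(triethylsilyloxy)cyclohex-2-en-1-one | CCCCCCCCCCCCCCCCCCC[C@]1(O[Si](CC)(CC)CC)CC=CC(=O)C1
F8 | step 3 | 2-(2-nonadecyl-1,3-dioxolan-2-yl)ethanol | CCCCCCCCCCCCCCCCCCCC1(CCO)OCCO1
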